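## Retrosynthetic overview

1. The target is methyl 2α-acetoxy-3α,9β-dihydroxylabd-13(E)-en-15-oate. The C-2 acetate comes from selective acylation of a 2α,3α-diol, the diol from α-face OsO4 dihydroxylation of a Δ2 olefin, and the E-enoate from carboalumination/methoxycarbonylation of a terminal alkyne.
2. Key disconnection: the C8–C9 bond of ring B (C5–C6–C7–C8–C9–C10). The tertiary carbinol C-9 sits between quaternary C-10 and the methyl-bearing C-8, with 9-OH trans to the C-17 methyl. This 1-hydroxy-2-methylcyclohexane unit is the retron of a 6-exo ketyl–olefin cyclisation of a monocyclic C-9 ketone onto a C8=C17 vinyl group.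
3. The seco-ketone comes from Grignard addition of the C11–C14 alkyne unit to a C-9 aldehyde on ring A. Ring A (C1–C5, C10), with its trans-related C-5 and C-10 centres, comes from an auxiliary-controlled Diels–Alder reaction of (E)-2-methylhepta-2,6-dienal with a 1-amino-3-siloxy diene, followed by C-4 gem-dimethylation and conversion of the enone into the Δ2 olefin.
4. Ring order: ring A (Diels–Alder, step 4), then ring B (SmI2, step 13).

Key step: step 13

Assumption (remark on the chemistry): the (2S,5S) antipode of the diphenylpyrrolidine auxiliary is taken to give the ring configuration drawn. If the first cycloadduct proves antipodal, the equally available (2R,5R)-amine is used and nothing else changes.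

## Route

Step 1
Reactants: 1 (2S,5S)-2,5-diphenylpyrrolidine; 2 (E)-4-methoxybut-3-en-2-one
Product: 3 (E)-4-[(2S,5S)-2,5-diphenylpyrrolidin-1-yl]but-3-en-2-one
Conditions: THF, rt
Reagents that add atoms: none
Why: Addition–elimination (vinylogous transamidation) of the secondary amine on the β-methoxy enone should give the E-vinylogous amide with loss of methanol, leaving the auxiliary stereocentres untouched.

Step 2
Reactants: 3 (E)-4-[(2S,5S)-2,5-diphenylpyrrolidin-1-yl]but-3-en-2-one
Product: 5 (2S,5S)-1-[(1E)-3-(tert-butyldimethylsilyloxy)buta-1,3-dien-1-yl]-2,5-diphenylpyrrolidine, via potassium dienolate 4 (not isolated)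
Conditions: KHMDS, THF, −78 °C; then TBSCl, −78 °C → rt
Reagents that add atoms: tert-butyldimethylsilyl chloride, CC(C)(C)[Si](C)(C)Cl
Why: Kinetic deprotonation of the methyl ketone and O-silylation of the cross-conjugated enolate is the standard preparation of 1-amino-3-siloxy dienes.

Step 3
Reactants: 6 pent-4-enal; 7 2-(triphenylphosphoranylidene)propanal
Product: 8 (E)-2-methylhepta-2,6-dienal
Conditions: toluene, 90 °C
Reagents that add atoms: none
Why: Wittig olefination with the stabilised α-methyl formyl ylide should give the trisubstituted enal with E geometry, which later fixes the trans relationship of the C-10 acyl group and the C-5 side chain.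

Step 4
Reactants: 8 (E)-2-methylhepta-2,6-dienal; 5 (2S,5S)-1-[(1E)-3-(tert-butyldimethylsilyloxy)buta-1,3-dien-1-yl]-2,5-diphenylpyrrolidine
Product: 9 (1R,6S)-6-(but-3-en-1-yl)-4-[(tert-butyldimethylsilyl)oxy]-2-[(2S,5S)-2,5-diphenylpyrrolidin-1-yl]-1-methylcyclohex-3-ene-1-carbaldehyde (amino-bearing C-2 as formed in the endo mode)
Conditions: toluene, rt → 50 °C; concentrated and used crude
Reagents that add atoms: none
Why: In this thermal Diels–Alder reaction of an electron-rich 1-amino-3-siloxy diene with an α-substituted enal, the amino terminus bonds to the α-carbon and the CH2 terminus to the β-carbon, the suprafacial addition carries the E geometry into the trans formyl/butenyl relationship, and the endo (formyl) transition state with both dienophile alkyl groups pointing away from the diene, together with shielding of one diene face by the C2-symmetric auxiliary, should set the future C-10 and C-5.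

Step 5
Reactants: 10 (4-bromobut-1-yn-1-yl)trimethylsilane
Product: 11 [4-(trimethylsilyl)but-3-yn-1-yl]magnesium bromide
Conditions: Mg turnings, cat. I2, THF, 40 °C
Reagents that add atoms: magnesium, [Mg]
Why: Grignard formation by magnesium insertion into the primary C–Br bond should proceed normally because the silyl group masks the acidic alkyne C–H.

Step 6
Reactants: 9 cycloadduct aldehyde; 11 [4-(trimethylsilyl)but-3-yn-1-yl]magnesium bromide
Product: 13 (4R,5S)-5-(but-3-en-1-yl)-4-[1-hydroxy-5-(trimethylsilyl)pent-4-yn-1-yl]-4-methylcyclohex-2-en-1-one (both carbinol epimers), via magnesium alkoxide 12 (not isolated)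
Conditions: THF, −78 → 0 °C; then 1 M HCl, THF, 0 °C → rt
Reagents that add atoms: none
Why: Grignard 1,2-addition to the non-enolisable aldehyde (the only electrophile while the enone is still masked as the β-amino silyl enol ether), then acid hydrolysis of the enol ether and E1cB loss of the auxiliary amine, should unveil the enone; the new carbinol centre forms without control and is removed by oxidation in step 12.

Step 7
Reactants: 13 hydroxy enone
Product: 14 (4R,5S)-5-(but-3-en-1-yl)-4-{1-[(tert-butyldimethylsilyl)oxy]-5-(trimethylsilyl)pent-4-yn-1-yl}-4-methylcyclohex-2-en-1-one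
Conditions: TBSOTf, 2,6-lutidine, CH2Cl2, −78 → 0 °C
Reagents that add atoms: tert-butyldimethylsilyl trifluoromethanesulfonate, CC(C)(C)[Si](C)(C)OS(=O)(=O)C(F)(F)F
Why: Silylation of the hindered secondary alcohol with the silyl triflate should protect it against vinylogous retro-aldol cleavage and O-alkylation in the enolate steps.

Step 8
Reactants: 14 silyl ether enone
Product: 16 (4S,5R)-5-(but-3-en-1-yl)-4-{1-[(tert-butyldimethylsilyl)oxy]-5-(trimethylsilyl)pent-4-yn-1-yl}-4,6,6-trimethylcyclohex-2-en-1-one, via monomethyl enone 15 (not isolated)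
Conditions: LDA, THF, −78 °C, MeI; then LDA, MeI, DMPU, −78 → 0 °C
Reagents that add atoms: iodomethane, CI
Why: Because the γ-carbon is quaternary the enone can enolise only at the α′-CH2, so two successive kinetic enolate alkylations should build the C-4 gem-dimethyl group next to C-5; the transient methyl-bearing stereocentre disappears in the second alkylation.

Step 9
Reactants: 16 gem-dimethyl enone
Product: 18 (4S,5R)-5-(but-3-en-1-yl)-4-{1-[(tert-butyldimethylsilyl)oxy]-5-(trimethylsilyl)pent-4-yn-1-yl}-4,6,6-trimethylcyclohex-1-en-1-yl trifluoromethanesulfonate, via lithium enolate 17 (not isolated)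
Conditions: L-Selectride, THF, −78 °C; then PhNTf2, −78 °C → rt
Reagents that add atoms: N-phenylbis(trifluoromethanesulfonimide), O=S(=O)(N(c1ccccc1)S(=O)(=O)C(F)(F)F)C(F)(F)F
Why: Conjugate hydride reduction of the cyclohexenone, which has no β-substituent and a carbonyl shielded by the gem-dimethyl group, should give the regiodefined lithium enolate, which is trapped on oxygen as the C2=C3 enol triflate.

Step 10
Reactants: 18 enol triflate
Product: 19 tert-butyl({1-[(1S,6S)-6-(but-3-en-1-yl)-1,5,5-trimethylcyclohex-3-en-1-yl]-5-(trimethylsilyl)pent-4-yn-1-yl}oxy)dimethylsilane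
Conditions: Pd(OAc)2 (cat.), PPh3, Bu3N, HCO2H, DMF, 60 °C
Reagents that add atoms: none
Why: Palladium-catalysed formate reduction of the enol triflate (oxidative addition, formate exchange, decarboxylation, reductive elimination) should replace OTf by H and leave the C2=C3 olefin in place.

Step 11
Reactants: 19 bis-silyl olefin
Product: 20 1-[(1S,6S)-6-(but-3-en-1-yl)-1,5,5-trimethylcyclohex-3-en-1-yl]pent-4-yn-1-ol (both carbinol epimers)
Conditions: TBAF, THF, rt → 50 °C
Reagents that add atoms: none
Why: Fluoride-induced desilylation should cleave the silyl ether and the alkynyl C–Si bond in one operation.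

Step 12
Reactants: 20 secondary alcohol
Product: 21 1-[(1S,6S)-6-(but-3-en-1-yl)-1,5,5-trimethylcyclohex-3-en-1-yl]pent-4-yn-1-one
Conditions: Dess–Martin periodinane, CH2Cl2, rt
Reagents that add atoms: none
Why: Dess–Martin oxidation of the neopentyl secondary alcohol should converge both carbinol epimers on the single C-9 ketone without touching the olefins or the alkyne.

Step 13
Reactants: 21 seco-ketone
Product: 24 (1S,2R,4aS,8aS)-1-(but-3-yn-1-yl)-2,5,5,8a-tetramethyl-1,2,3,4,4a,5,8,8a-octahydronaphthalen-1-ol, via samarium ketyl 22 (not isolated), via cyclised alkylsamarium alkoxide 23 (not isolated)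
Conditions: SmI2 (3 equiv), HMPA (12 equiv), t-BuOH (3 equiv), THF, 0 °C → rt, slow addition of 21
Reagents that add atoms: none
Why: SmI2–HMPA should reduce the hindered C-9 ketone to samarium ketyl 22, whose carbon adds to the internal carbon (C-8) of the vinyl group to form the C8–C9 bond, after which the primary C-17 radical is reduced by a second Sm(II) to alkylsamarium 23 and protonated by t-BuOH to give the C-17 methyl group. The closest known reaction type is the SmI2–HMPA ketyl–olefin cyclisation of unactivated olefinic ketones, which gives 2-methylcycloalkanols with the hydroxyl trans to the new methyl group. Ring B closes in the 6-exo-trig mode through a chair transition state that is trans-fused to ring A, because the acyl and butenyl groups are trans-diequatorial on adjacent ring carbons. At C-8 the vinyl terminus takes the pseudo-equatorial position to avoid a 1,3-diaxial contact with the axial C-10 methyl, giving the 8α-methyl group (8R); at C-9 the HMPA-ligated O–Sm group takes the open equatorial site, with the oxygen near the C-10 methyl and the alkynyl chain anti to it, so the chain ends axial and the hydroxyl β (9S). The step needs chemoselective 6-exo attack on the C8=C17 olefin: the ketyl can reach the ring olefin and the alkyne only through 4-exo or 5-endo modes, the quaternary C-10 and the ring hold the reacting ends together (Thorpe–Ingold effect), and slow addition of 21 to excess Sm(II) keeps reduction of the C-17 radical faster than its 6-exo-dig addition to the alkyne.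

Step 14
Reactants: 24 decalinol alkyne
Product: 26 methyl (2E)-5-[(1S,2R,4aS,8aS)-1-hydroxy-2,5,5,8a-tetramethyl-1,2,3,4,4a,5,8,8a-octahydronaphthalen-1-yl]-3-methylpent-2-enoate, via alkenylalane 25 (not isolated)
Conditions: Me3Al, Cp2ZrCl2, CH2Cl2, 0 °C → rt; then ClCO2Me, 0 °C → rt
Reagents that add atoms: trimethylaluminium, C[Al](C)C; methyl chloroformate, COC(=O)Cl
Why: Negishi zirconium-catalysed carboalumination adds Me–Al syn across the terminal alkyne with methyl on the internal carbon, and acylation of the alkenylalane with retention should give the E-β-methyl enoate while the tertiary alcohol is carried as its aluminium alkoxide.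

Step 15
Reactants: 26 hydroxy enoate
Product: 27 methyl (2E)-5-[(1S,2R,4aS,6S,7R,8aS)-1,6,7-trihydroxy-2,5,5,8a-tetramethyldecahydronaphthalen-1-yl]-3-methylpent-2-enoate
Conditions: OsO4 (cat.), NMO, acetone–H2O, rt
Reagents that add atoms: osmium tetroxide, O=[Os](=O)(=O)=O (transfers both oxygen atoms, catalytic); N-methylmorpholine N-oxide, C[N+]1([O-])CCOCC1, and water, O (net oxygen sources)
Why: Catalytic syn-dihydroxylation (Upjohn conditions) should occur on the α-face of the C2=C3 olefin, because the β-face is shielded by the axial C-10 and 4β methyl groups, giving the 2α,3α-diol (2R,3S), while the electron-poor trisubstituted enoate reacts much more slowly.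

Step 16
Reactants: 27 triol
Product: 28 methyl (2E)-5-[(1S,2R,4aS,6S,7R,8aS)-7-(acetyloxy)-1,6-dihydroxy-2,5,5,8a-tetramethyldecahydronaphthalen-1-yl]-3-methylpent-2-enoate (CNP0135744.1)
Conditions: Ac2O (1.2 equiv), pyridine, CH2Cl2, 0 °C → rt
Reagents that add atoms: acetic anhydride, CC(=O)OC(C)=O
Why: Acylation should select the equatorial secondary 2α-hydroxyl, since the axial 3α-hydroxyl is neopentyl (next to the gem-dimethyl carbon) and the 9-hydroxyl is tertiary.

## Compound list

The change of descriptors along 9–21 reflects CIP priority changes only; the spatial arrangement at the two ring stereocentres is constant.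

1 | (2S,5S)-2,5-diphenylpyrrolidine | N1[C@H](c2ccccc2)CC[C@H]1c1ccccc1 | starting material
2 | (E)-4-methoxybut-3-en-2-one | CO/C=C/C(C)=O | starting material
3 | (E)-4-[(2S,5S)-2,5-diphenylpyrrolidin-1-yl]but-3-en-2-one | CC(=O)/C=C/N1[C@H](c2ccccc2)CC[C@H]1c1ccccc1 | intermediate
4 | potassium (1E)-1-[(2S,5S)-2,5-diphenylpyrrolidin-1-yl]buta-1,3-dien-3-olate | C=C([O-])/C=C/N1[C@H](c2ccccc2)CC[C@H]1c1ccccc1.[K+] | intermediate (not isolated)
5 | (2S,5S)-1-[(1E)-3-(tert-butyldimethylsilyloxy)buta-1,3-dien-1-yl]-2,5-diphenylpyrrolidine | C=C(O[Si](C)(C)C(C)(C)C)/C=C/N1[C@H](c2ccccc2)CC[C@H]1c1ccccc1 | intermediate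
6 | pent-4-enal | C=CCCC=O | starting material
7 | 2-(triphenylphosphoranylidene)propanal | CC(C=O)=P(c1ccccc1)(c1ccccc1)c1ccccc1 | starting material
8 | (E)-2-methylhepta-2,6-dienal | C=CCC/C=C(\C)C=O | intermediate
9 | (1R,6S)-6-(but-3-en-1-yl)-4-[(tert-butyldimethylsilyl)oxy]-2-[(2S,5S)-2,5-diphenylpyrrolidin-1-yl]-1-methylcyclohex-3-ene-1-carbaldehyde (formyl trans to butenyl; amino-bearing carbon as formed) | O=C[C@]1(C)[C@@H](CCC=C)CC(O[Si](C)(C)C(C)(C)C)=CC1N2[C@H](c3ccccc3)CC[C@H]2c4ccccc4 | intermediate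
10 | (4-bromobut-1-yn-1-yl)trimethylsilane | C[Si](C)(C)C#CCCBr | starting material
11 | [4-(trimethylsilyl)but-3-yn-1-yl]magnesium bromide | C[Si](C)(C)C#CCC[Mg]Br | intermediate
12 | bromomagnesium 1-{(1R,6S)-6-(but-3-en-1-yl)-4-[(tert-butyldimethylsilyl)oxy]-2-[(2S,5S)-2,5-diphenylpyrrolidin-1-yl]-1-methylcyclohex-3-en-1-yl}-5-(trimethylsilyl)pent-4-yn-1-olate | [Mg+2].[Br-].[O-]C(CCC#C[Si](C)(C)C)[C@]1(C)[C@@H](CCC=C)CC(O[Si](C)(C)C(C)(C)C)=CC1N2[C@H](c3ccccc3)CC[C@H]2c4ccccc4 | intermediate (not isolated)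
13 | (4R,5S)-5-(but-3-en-1-yl)-4-[1-hydroxy-5-(trimethylsilyl)pent-4-yn-1-yl]-4-methylcyclohex-2-en-1-one (carbinol epimers) | OC(CCC#C[Si](C)(C)C)[C@]1(C)[C@@H](CCC=C)CC(=O)C=C1 | intermediate
14 | (4R,5S)-5-(but-3-en-1-yl)-4-{1-[(tert-butyldimethylsilyl)oxy]-5-(trimethylsilyl)pent-4-yn-1-yl}-4-methylcyclohex-2-en-1-one | CC(C)(C)[Si](C)(C)OC(CCC#C[Si](C)(C)C)[C@]1(C)[C@@H](CCC=C)CC(=O)C=C1 | intermediate
15 | (4S,5S)-5-(but-3-en-1-yl)-4-{1-[(tert-butyldimethylsilyl)oxy]-5-(trimethylsilyl)pent-4-yn-1-yl}-4,6-dimethylcyclohex-2-en-1-one (C-6 epimers) | CC(C)(C)[Si](C)(C)OC(CCC#C[Si](C)(C)C)[C@]1(C)[C@@H](CCC=C)C(C)C(=O)C=C1 | intermediate (not isolated)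
16 | (4S,5R)-5-(but-3-en-1-yl)-4-{1-[(tert-butyldimethylsilyl)oxy]-5-(trimethylsilyl)pent-4-yn-1-yl}-4,6,6-trimethylcyclohex-2-en-1-one | CC(C)(C)[Si](C)(C)OC(CCC#C[Si](C)(C)C)[C@]1(C)[C@@H](CCC=C)C(C)(C)C(=O)C=C1 | intermediate
17 | lithium (4S,5R)-5-(but-3-en-1-yl)-4-{1-[(tert-butyldimethylsilyl)oxy]-5-(trimethylsilyl)pent-4-yn-1-yl}-4,6,6-trimethylcyclohex-1-en-1-olate | [Li+].CC(C)(C)[Si](C)(C)OC(CCC#C[Si](C)(C)C)[C@]1(C)[C@@H](CCC=C)C(C)(C)C([O-])=CC1 | intermediate (not isolated)
18 | (4S,5R)-5-(but-3-en-1-yl)-4-{1-[(tert-butyldimethylsilyl)oxy]-5-(trimethylsilyl)pent-4-yn-1-yl}-4,6,6-trimethylcyclohex-1-en-1-yl trifluoromethanesulfonate | CC(C)(C)[Si](C)(C)OC(CCC#C[Si](C)(C)C)[C@]1(C)[C@@H](CCC=C)C(C)(C)C(OS(=O)(=O)C(F)(F)F)=CC1 | intermediate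
19 | tert-butyl({1-[(1S,6S)-6-(but-3-en-1-yl)-1,5,5-trimethylcyclohex-3-en-1-yl]-5-(trimethylsilyl)pent-4-yn-1-yl}oxy)dimethylsilane | CC(C)(C)[Si](C)(C)OC(CCC#C[Si](C)(C)C)[C@]1(C)[C@@H](CCC=C)C(C)(C)C=CC1 | intermediate
20 | 1-[(1S,6S)-6-(but-3-en-1-yl)-1,5,5-trimethylcyclohex-3-en-1-yl]pent-4-yn-1-ol (carbinol epimers) | OC(CCC#C)[C@]1(C)[C@@H](CCC=C)C(C)(C)C=CC1 | intermediate
21 | 1-[(1S,6S)-6-(but-3-en-1-yl)-1,5,5-trimethylcyclohex-3-en-1-yl]pent-4-yn-1-one | O=C(CCC#C)[C@]1(C)[C@@H](CCC=C)C(C)(C)C=CC1 | intermediate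
22 | diiodosamarium(III) ketyl of 21 (radical at the carbinol carbon) | [Sm+3].[I-].[I-].[O-][C](CCC#C)[C@]1(C)[C@@H](CCC=C)C(C)(C)C=CC1 | intermediate (not isolated)
23 | cyclised C-17 alkylsamarium(III) samarium(III) alkoxide of 24 | [Sm+3].[Sm+3].[I-].[I-].[I-].[I-].C#CCC[C@]1([O-])[C@H]([CH2-])CC[C@H]2C(C)(C)C=CC[C@@]21C | intermediate (not isolated)
24 | (1S,2R,4aS,8aS)-1-(but-3-yn-1-yl)-2,5,5,8a-tetramethyl-1,2,3,4,4a,5,8,8a-octahydronaphthalen-1-ol | C#CCC[C@]1(O)[C@H](C)CC[C@H]2C(C)(C)C=CC[C@@]21C | intermediate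
25 | (E)-alkenyl(dimethyl)alane of 24 with the 9-oxygen as its dimethylaluminium alkoxide | C[Al](C)/C=C(\C)CC[C@]1(O[Al](C)C)[C@H](C)CC[C@H]2C(C)(C)C=CC[C@@]21C | intermediate (not isolated)
26 | methyl (2E)-5-[(1S,2R,4aS,8aS)-1-hydroxy-2,5,5,8a-tetramethyl-1,2,3,4,4a,5,8,8a-octahydronaphthalen-1-yl]-3-methylpent-2-enoate | COC(=O)/C=C(\C)CC[C@]1(O)[C@H](C)CC[C@H]2C(C)(C)C=CC[C@@]21C | intermediate
27 | methyl (2E)-5-[(1S,2R,4aS,6S,7R,8aS)-1,6,7-trihydroxy-2,5,5,8a-tetramethyldecahydronaphthalen-1-yl]-3-methylpent-2-enoate | COC(=O)/C=C(\C)CC[C@]1(O)[C@H](C)CC[C@H]2C(C)(C)[C@H](O)[C@H](O)C[C@@]21C | intermediate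
28 | methyl (2E)-5-[(1S,2R,4aS,6S,7R,8aS)-7-(acetyloxy)-1,6-dihydroxy-2,5,5,8a-tetramethyldecahydronaphthalen-1-yl]-3-methylpent-2-enoate (CNP0135744.1) | COC(=O)/C=C(\C)CC[C@]1(O)[C@H](C)CC[C@H]2C(C)(C)[C@H](O)[C@H](OC(C)=O)C[C@@]21C | target

## Step count and risks

Total step count: 16. Longest linear sequence: 14 steps (steps 1, 2, 4, 6–16).

Steps most likely to fail:

1. Step 13 (key step). The 6-exo closure onto an unactivated olefin may be slow, so simple reduction of the ketyl to the secondary alcohol could compete, and facial control at C-9 could erode. Fallback: activate the olefin as a polarity-matched acceptor with a traceless group. Setting out from 19, cross-metathesis with phenyl vinyl sulfone (second-generation ruthenium benzylidene catalyst, CH2Cl2, 40 °C) should give the (E)-vinyl sulfone F4. Buffered desilylation (TBAF/AcOH) should give the alcohol F5, and Dess–Martin oxidation the keto vinyl sulfone F6. SmI2–HMPA/MeOH should then close ring B quickly by ketyl addition to the vinyl sulfone, giving the cyclised sulfone F7. Reductive desulfonylation (excess SmI2–HMPA in the same flask, or Mg/MeOH) returns to the route at 24.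

2. Step 4. The trisubstituted enal may react sluggishly, and incomplete control of diene face or endo/exo mode would lower the enantiomeric purity of all later compounds. Fallback: catalyst control with a different diene. Setting out from 8, Diels–Alder reaction with 2-(triisopropylsilyloxy)buta-1,3-diene under a triflimide-activated (R)-o-tolyl oxazaborolidine of the CBS type (CH2Cl2, −78 °C) should give the silyl enol ether aldehyde F1. Addition of Grignard reagent 11 should give the carbinol F2, and TBSOTf/2,6-lutidine the bis-silyl compound F3. Saegusa–Ito oxidation (Pd(OAc)2, MeCN) of the regiodefined silyl enol ether returns to the route at 14.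

3. Step 14. Acylation of the alkenylalane by methyl chloroformate may be incomplete in the presence of the neighbouring aluminium alkoxide, so protodealumination on work-up would give the 2-methylalkene instead of the ester. Fallback: separate the C–C bond formation from the carboalumination. Setting out from 24, the same carboalumination followed by quenching alkenylalane 25 with iodine should give the (E)-vinyl iodide F8. Palladium-catalysed methoxycarbonylation (PdCl2(PPh3)2, CO 1 atm, MeOH, Et3N, 50 °C) returns to the route at 26.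

Further compounds
F1 | step 4 | (1S,6S)-6-(but-3-en-1-yl)-1-methyl-4-[(triisopropylsilyl)oxy]cyclohex-3-ene-1-carbaldehyde | O=C[C@]1(C)[C@@H](CCC=C)CC(O[Si](C(C)C)(C(C)C)C(C)C)=CC1
F2 | step 4 | 1-{(1S,6S)-6-(but-3-en-1-yl)-1-methyl-4-[(triisopropylsilyl)oxy]cyclohex-3-en-1-yl}-5-(trimethylsilyl)pent-4-yn-1-ol (carbinol epimers) | OC(CCC#C[Si](C)(C)C)[C@]1(C)[C@@H](CCC=C)CC(O[Si](C(C)C)(C(C)C)C(C)C)=CC1
F3 | step 4 | tert-butyldimethylsilyl ether of F2 | CC(C)(C)[Si](C)(C)OC(CCC#C[Si](C)(C)C)[C@]1(C)[C@@H](CCC=C)CC(O[Si](C(C)C)(C(C)C)C(C)C)=CC1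
F4 | step 13 | tert-butyl({1-[(1S,6S)-1,5,5-trimethyl-6-[(3E)-4-(phenylsulfonyl)but-3-en-1-yl]cyclohex-3-en-1-yl]-5-(trimethylsilyl)pent-4-yn-1-yl}oxy)dimethylsilane | CC(C)(C)[Si](C)(C)OC(CCC#C[Si](C)(C)C)[C@]1(C)[C@@H](CC/C=C/S(=O)(=O)c2ccccc2)C(C)(C)C=CC1
F5 | step 13 | 1-{(1S,6S)-1,5,5-trimethyl-6-[(3E)-4-(phenylsulfonyl)but-3-en-1-yl]cyclohex-3-en-1-yl}pent-4-yn-1-ol (carbinol epimers) | OC(CCC#C)[C@]1(C)[C@@H](CC/C=C/S(=O)(=O)c2ccccc2)C(C)(C)C=CC1
F6 | step 13 | 1-{(1S,6S)-1,5,5-trimethyl-6-[(3E)-4-(phenylsulfonyl)but-3-en-1-yl]cyclohex-3-en-1-yl}pent-4-yn-1-one | O=C(CCC#C)[C@]1(C)[C@@H](CC/C=C/S(=O)(=O)c2ccccc2)C(C)(C)C=CC1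
F7 | step 13 | (1S,2R,4aS,8aS)-1-(but-3-yn-1-yl)-5,5,8a-trimethyl-2-[(phenylsulfonyl)methyl]-1,2,3,4,4a,5,8,8a-octahydronaphthalen-1-ol | C#CCC[C@]1(O)[C@H](CS(=O)(=O)c3ccccc3)CC[C@H]2C(C)(C)C=CC[C@@]21C
F8 | step 14 | (1S,2R,4aS,8aS)-1-[(3E)-4-iodo-3-methylbut-3-en-1-yl]-2,5,5,8a-tetramethyl-1,2,3,4,4a,5,8,8a-octahydronaphthalen-1-ol | I/C=C(\C)CC[C@]1(O)[C@H](C)CC[C@H]2C(C)(C)C=CC[C@@]21C
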